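Ring numbering used: C1 carries the aryl–aryl bond, C2 the hydroxyl, C3 and C4 the methoxy groups, C5 hydrogen and C6 the side chain C7–C9. Everything rests on cutting C6–C7 and C6'–C7' back to allyl ethers on O3 and O3' of a preformed biaryl. Because C6 is para to O3 and both carbons ortho to O3 (C2, C4) already bear oxygen, one heating sends each allyl group through a Claisen shift and then a Cope shift onto C6. This installs both three-carbon chains beside the axis and frees the C3 phenols for methylation. The precursor, 3,3'-bis(allyloxy)-4,4'-dimethoxy-2,2'-bis(methoxymethoxy)biphenyl, has only two ortho substituents on its axis and comes from o-vanillin by MOM-directed lithiation and oxidative dimerisation.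

Key step: step 7

Assumption: the target SMILES carries no stereocentre and no axial descriptor, so the tetra-ortho-substituted biaryl axis is made as the racemate.

Step 1
Reactants: 1 o-vanillin (2-hydroxy-3-methoxybenzaldehyde); 2 benzyl bromide
Product: 3 2-(benzyloxy)-3-methoxybenzaldehyde
Conditions: BnBr, K2CO3, DMF, 60 °C
Reagents that add atoms: benzyl bromide, BrCc1ccccc1
Why: Williamson etherification, in which K2CO3 in DMF opens the hydrogen bond between the phenol and the aldehyde and the phenoxide is benzylated without touching the aldehyde.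

Step 2
Reactants: 3 2-(benzyloxy)-3-methoxybenzaldehyde
Product: 5 2-(benzyloxy)-3-methoxyphenol, via aryl formate 4 (not isolated)
Conditions: mCPBA, CH2Cl2, 0 °C to rt; aqueous wash; then K2CO3 (cat.), MeOH, rt
Reagents that add atoms: 3-chloroperoxybenzoic acid (mCPBA), OOC(=O)c1cccc(Cl)c1
Why: Baeyer–Villiger oxidation in its Dakin-type form, in which the electron-rich ortho-alkoxyaryl group migrates in preference to hydride to give the aryl formate, which mild base methanolyses while the benzyl and methyl ethers stay inert.

Step 3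
Reactants: 5 2-(benzyloxy)-3-methoxyphenol; 6 chloromethyl methyl ether
Product: 7 2-(benzyloxy)-1-methoxy-3-(methoxymethoxy)benzene
Conditions: NaH, THF/DMF, 0 °C; then MOMCl, 0 °C to rt
Reagents that add atoms: chloromethyl methyl ether, COCCl
Why: Williamson-type O-alkylation of the sodium phenoxide with the reactive α-chloro ether installs the MOM acetal, which later serves both as ortho-directing group and as protecting group for O2.

Step 4
Reactants: 7 2-(benzyloxy)-1-methoxy-3-(methoxymethoxy)benzene (two molecules)
Product: 9 3,3'-bis(benzyloxy)-4,4'-dimethoxy-2,2'-bis(methoxymethoxy)-1,1'-biphenyl, via aryllithium 8 (not isolated)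
Conditions: n-BuLi, TMEDA, THF, 0 °C; then anhydrous CuCl2, −78 °C to rt
Reagents that add atoms: none
Why: Directed ortho-metalation followed by oxidative homocoupling, in which OMOM outranks OMe as director and has only one free ortho position (C4 of 7), the O3 benzyl group (chosen because an allyl ether would not survive butyllithium) should tolerate n-BuLi at 0 °C, and divalent copper chloride oxidises the aryllithium to the symmetrical biaryl.

Step 5
Reactants: 9 3,3'-bis(benzyloxy)-4,4'-dimethoxy-2,2'-bis(methoxymethoxy)-1,1'-biphenyl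
Product: 10 4,4'-dimethoxy-2,2'-bis(methoxymethoxy)-[1,1'-biphenyl]-3,3'-diol
Conditions: H2 (1 atm), 10% Pd/C, EtOAc, rt
Reagents that add atoms: none
Why: Catalytic hydrogenolysis of the two benzyl aryl ethers under neutral conditions should leave the MOM acetals, the methyl ethers and the biaryl untouched.

Step 6
Reactants: 10 4,4'-dimethoxy-2,2'-bis(methoxymethoxy)-[1,1'-biphenyl]-3,3'-diol; 11 allyl bromide
Product: 12 3,3'-bis(allyloxy)-4,4'-dimethoxy-2,2'-bis(methoxymethoxy)-1,1'-biphenyl
Conditions: allyl bromide, K2CO3, acetone, reflux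
Reagents that add atoms: allyl bromide, C=CCBr
Why: Williamson O-allylation of both C3 phenoxides at a temperature far below that needed for sigmatropic rearrangement, so the bis(allyl ether) should be isolable.

Step 7
Reactants: 12 3,3'-bis(allyloxy)-4,4'-dimethoxy-2,2'-bis(methoxymethoxy)-1,1'-biphenyl
Product: 18 6,6'-diallyl-4,4'-dimethoxy-2,2'-bis(methoxymethoxy)-[1,1'-biphenyl]-3,3'-diol, via ring A ortho-dienone 13 (not isolated), via ring A para-dienone 14 (not isolated), via monophenol 15 (not isolated), via ring B ortho-dienone 16 (not isolated), via ring B para-dienone 17 (not isolated)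
Conditions: PhNEt2 (degassed), 200 °C, sealed tube, argon
Reagents that add atoms: none
Why: On each ring an aromatic Claisen [3,3] shift moves the allyl group from O3 to C4 (drawn; a shift to C2 is the equivalent detour), giving a cyclohexa-2,4-dienone that cannot enolise because that carbon bears OMe or OMOM; a Cope [3,3] shift then passes the allyl group to C6, and the resulting cyclohexa-2,5-dienone loses H6 to give the C3 phenol, so that C6–C7 and C6'–C7' are formed. The closest known reaction type is the para-Claisen rearrangement of allyl 2,6-dialkoxyphenyl ethers, run here twice on one biaryl. No ring is closed and no stereocentre is created; the axis, now flanked by four ortho groups, arises as the racemate. The selectivity needed is C6 over C5, and the substrate secures it because C6 is the only hydrogen-bearing carbon that two consecutive [3,3] shifts from O3 can reach (C5 is meta to O3), while the dienones formed via C2 and via C4 converge on C6. The basic amine solvent buffers the liberated phenols so that the MOM acetals should survive, and exclusion of air limits oxidation of the electron-rich phenols.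

Step 8
Reactants: 18 6,6'-diallyl-4,4'-dimethoxy-2,2'-bis(methoxymethoxy)-[1,1'-biphenyl]-3,3'-diol; 19 iodomethane
Product: 20 6,6'-diallyl-3,3',4,4'-tetramethoxy-2,2'-bis(methoxymethoxy)-1,1'-biphenyl
Conditions: MeI, K2CO3, DMF, rt
Reagents that add atoms: iodomethane, CI
Why: Williamson methylation of the two liberated C3 phenols, the only acidic sites, turns them into the C3 methoxy groups of the target while the terminal alkenes and MOM acetals are unaffected.

Step 9
Reactants: 20 6,6'-diallyl-3,3',4,4'-tetramethoxy-2,2'-bis(methoxymethoxy)-1,1'-biphenyl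
Product: 21 3,3',4,4'-tetramethoxy-2,2'-bis(methoxymethoxy)-6,6'-bis(2-oxopropyl)-1,1'-biphenyl
Conditions: PdCl2 (20 mol %), CuCl (40 mol %), O2 (1 atm), DMF/H2O 7:1, rt
Reagents that add atoms: water, O
Why: Tsuji–Wacker oxidation, in which divalent palladium activates each terminal alkene for Markovnikov attack of water at C8, β-hydride elimination and tautomerisation give the methyl ketone, copper chloride with O2 reoxidises zerovalent palladium, and the DMF-buffered medium should spare the MOM acetals while no free phenol is exposed to the oxidant.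

Step 10
Reactants: 21 3,3',4,4'-tetramethoxy-2,2'-bis(methoxymethoxy)-6,6'-bis(2-oxopropyl)-1,1'-biphenyl
Product: 22 2,2'-dihydroxy-3,3',4,4'-tetramethoxy-6,6'-bis(2-oxopropyl)-1,1'-biphenyl (target)
Conditions: 3 M HCl (aq), THF, 40 °C
Reagents that add atoms: none
Why: Acid-catalysed hydrolysis of the two aryl MOM acetals through the oxocarbenium ion frees the C2 phenols, and dilute aqueous acid without an alcohol avoids ketal formation while the aryl methyl ethers and the ketones remain intact.

Compound list
1 | o-vanillin (2-hydroxy-3-methoxybenzaldehyde) | COc1cccc(C=O)c1O | starting material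
2 | benzyl bromide | BrCc1ccccc1 | starting material
3 | 2-(benzyloxy)-3-methoxybenzaldehyde | COc1cccc(C=O)c1OCc1ccccc1 | intermediate
4 | 2-(benzyloxy)-3-methoxyphenyl formate (not isolated) | COc1cccc(OC=O)c1OCc1ccccc1 | intermediate
5 | 2-(benzyloxy)-3-methoxyphenol | COc1cccc(O)c1OCc1ccccc1 | intermediate
6 | chloromethyl methyl ether | COCCl | starting material
7 | 2-(benzyloxy)-1-methoxy-3-(methoxymethoxy)benzene | COCOc1cccc(OC)c1OCc1ccccc1 | intermediate
8 | [3-(benzyloxy)-4-methoxy-2-(methoxymethoxy)phenyl]lithium (not isolated) | [Li]c1ccc(OC)c(OCc2ccccc2)c1OCOC | intermediate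
9 | 3,3'-bis(benzyloxy)-4,4'-dimethoxy-2,2'-bis(methoxymethoxy)-1,1'-biphenyl | COCOc1c(OCc2ccccc2)c(OC)ccc1-c1ccc(OC)c(OCc2ccccc2)c1OCOC | intermediate
10 | 4,4'-dimethoxy-2,2'-bis(methoxymethoxy)-[1,1'-biphenyl]-3,3'-diol | COCOc1c(O)c(OC)ccc1-c1ccc(OC)c(O)c1OCOC | intermediate
11 | allyl bromide | C=CCBr | starting material
12 | 3,3'-bis(allyloxy)-4,4'-dimethoxy-2,2'-bis(methoxymethoxy)-1,1'-biphenyl | C=CCOc1c(OC)ccc(-c2ccc(OC)c(OCC=C)c2OCOC)c1OCOC | intermediate
13 | ring A ortho-dienone: 6-allyl-3-[3-(allyloxy)-4-methoxy-2-(methoxymethoxy)phenyl]-6-methoxy-2-(methoxymethoxy)cyclohexa-2,4-dien-1-one (not isolated; configuration at the sp3 carbon immaterial) | O=C1C(OCOC)=C(c2ccc(OC)c(OCC=C)c2OCOC)C=CC1(OC)CC=C | intermediate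
14 | ring A para-dienone: 4-allyl-3-[3-(allyloxy)-4-methoxy-2-(methoxymethoxy)phenyl]-6-methoxy-2-(methoxymethoxy)cyclohexa-2,5-dien-1-one (not isolated; configuration at the sp3 carbon immaterial) | O=C1C(OCOC)=C(c2ccc(OC)c(OCC=C)c2OCOC)C(CC=C)C=C1OC | intermediate
15 | monophenol: 6-allyl-3'-(allyloxy)-4,4'-dimethoxy-2,2'-bis(methoxymethoxy)-[1,1'-biphenyl]-3-ol (not isolated) | COCOc1c(O)c(OC)cc(CC=C)c1-c1ccc(OC)c(OCC=C)c1OCOC | intermediate
16 | ring B ortho-dienone: 6-allyl-3-[6-allyl-3-hydroxy-4-methoxy-2-(methoxymethoxy)phenyl]-6-methoxy-2-(methoxymethoxy)cyclohexa-2,4-dien-1-one (not isolated; configuration at the sp3 carbon immaterial) | O=C1C(OCOC)=C(c2c(CC=C)cc(OC)c(O)c2OCOC)C=CC1(OC)CC=C | intermediate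
17 | ring B para-dienone: 4-allyl-3-[6-allyl-3-hydroxy-4-methoxy-2-(methoxymethoxy)phenyl]-6-methoxy-2-(methoxymethoxy)cyclohexa-2,5-dien-1-one (not isolated; configuration at the sp3 carbon immaterial) | O=C1C(OCOC)=C(c2c(CC=C)cc(OC)c(O)c2OCOC)C(CC=C)C=C1OC | intermediate
18 | 6,6'-diallyl-4,4'-dimethoxy-2,2'-bis(methoxymethoxy)-[1,1'-biphenyl]-3,3'-diol | COCOc1c(O)c(OC)cc(CC=C)c1-c1c(CC=C)cc(OC)c(O)c1OCOC | intermediate
19 | iodomethane | CI | starting material
20 | 6,6'-diallyl-3,3',4,4'-tetramethoxy-2,2'-bis(methoxymethoxy)-1,1'-biphenyl | COCOc1c(OC)c(OC)cc(CC=C)c1-c1c(CC=C)cc(OC)c(OC)c1OCOC | intermediate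
21 | 3,3',4,4'-tetramethoxy-2,2'-bis(methoxymethoxy)-6,6'-bis(2-oxopropyl)-1,1'-biphenyl | COCOc1c(OC)c(OC)cc(CC(C)=O)c1-c1c(CC(C)=O)cc(OC)c(OC)c1OCOC | intermediate
22 | 2,2'-dihydroxy-3,3',4,4'-tetramethoxy-6,6'-bis(2-oxopropyl)-1,1'-biphenyl (racemic axis) | COc1cc(CC(C)=O)c(-c2c(CC(C)=O)cc(OC)c(OC)c2O)c(O)c1OC | target

Total step count: 10. Longest linear sequence: 10 steps, from o-vanillin 1 to target 22.

Steps most likely to fail

Step 7. The twofold sigmatropic relay may stall after one ring, or the dienone intermediates may fragment with loss of the allyl group, or the MOM acetals may be cleaved at 200 °C. The fallback leaves the route at diol 10 and uses cross-coupling instead of rearrangement. Bromination para to each free hydroxyl (NBS, CHCl3, −40 °C, catalytic base) should give 6,6'-dibromo-4,4'-dimethoxy-2,2'-bis(methoxymethoxy)-[1,1'-biphenyl]-3,3'-diol F1. Methylation (MeI, K2CO3, DMF) should then give 6,6'-dibromo-3,3',4,4'-tetramethoxy-2,2'-bis(methoxymethoxy)-1,1'-biphenyl F2. A twofold Stille coupling with allyltributylstannane (Pd(PPh3)4, a zerovalent palladium complex, DMF, 100 °C) should deliver 20, where the main route resumes.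

Step 4. The copper-mediated oxidative dimerisation of the aryllithium may be inefficient, with proton return to 7 or chloride transfer in place of C–C coupling. The fallback sets out from 7 by way of the same aryllithium 8, which is quenched with I2 to give 2-(benzyloxy)-4-iodo-1-methoxy-3-(methoxymethoxy)benzene F3. This isolable iodide is then dimerised reductively by a classical Ullmann coupling (activated copper powder, DMF, 130 °C) to return to the route at 9.

Step 9. Palladium hydride species may isomerise the allyl groups into conjugation with the arenes, and the second alkene may be oxidised incompletely. The fallback sets out from 20 and replaces the direct oxidation by hydration followed by oxidation. Mukaiyama hydration (Co(acac)2, PhSiH3, O2, i-PrOH) should give the Markovnikov diol 1,1'-[4,4',5,5'-tetramethoxy-6,6'-bis(methoxymethoxy)-[1,1'-biphenyl]-2,2'-diyl]bis(propan-2-ol) F4 as a mixture of diastereomers of no consequence. Dess–Martin periodinane in CH2Cl2 then oxidises both secondary alcohols and returns to the route at 21.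

Further compounds
F1 | step 7 | 6,6'-dibromo-4,4'-dimethoxy-2,2'-bis(methoxymethoxy)-[1,1'-biphenyl]-3,3'-diol | COCOc1c(O)c(OC)cc(Br)c1-c1c(Br)cc(OC)c(O)c1OCOC
F2 | step 7 | 6,6'-dibromo-3,3',4,4'-tetramethoxy-2,2'-bis(methoxymethoxy)-1,1'-biphenyl | COCOc1c(OC)c(OC)cc(Br)c1-c1c(Br)cc(OC)c(OC)c1OCOC
F3 | step 4 | 2-(benzyloxy)-4-iodo-1-methoxy-3-(methoxymethoxy)benzene | COCOc1c(I)ccc(OC)c1OCc1ccccc1
F4 | step 9 | 1,1'-[4,4',5,5'-tetramethoxy-6,6'-bis(methoxymethoxy)-[1,1'-biphenyl]-2,2'-diyl]bis(propan-2-ol) (mixture of diastereomers) | COCOc1c(OC)c(OC)cc(CC(C)O)c1-c1c(CC(C)O)cc(OC)c(OC)c1OCOC
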